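**Assumptions:** the target SMILES is read as (5R) at the butenolide carbon and (2S) at the chromene carbon, with a (2E) trisubstituted alkene. Catalysts and ligands are treated as reagents. The sense of induction in the new step (Step 17) cannot be predicted, so the catalyst antipode that gives 5R is chosen by experiment.

## Retrosynthetic overview

1. Target 22 ⇐ aryl silyl ether 21 ⇐ C5 stereocentre set by a proposed catalytic enantioselective C5-protonation of 2-silyloxyfuran 20.
2. 20 ⇐ C5–CH2 bond from 5-lithiated silyloxyfuran 19 and (E)-allylic bromide 13.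
3. 13 ⇐ E-selective allylic oxidation of the prenyl terminus of chromene 11.
4. 11 ⇐ intramolecular Pd C–O coupling of Z-allylic tertiary alcohol 10 ⇐ Sonogashira coupling of dihaloarene 8 with (S)-alkynol 4; the chromene stereocentre comes from Sharpless epoxidation of geraniol.
5. Ring order: benzene ring bought (5); pyran ring closed in Step 9; five-membered lactone bought (14), carried as furan 19/20, and revealed as the butenolide in Step 17.

## Route

**Step 1**
Reactants: 1 geraniol
Product: 2 [(2S,3S)-3-methyl-3-(4-methylpent-3-en-1-yl)oxiran-2-yl]methanol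
Conditions: Ti(OiPr)4 (5 mol%), L-(+)-DET (7 mol%), t-BuOOH, 4 Å MS, CH2Cl2, −20 °C
Reagents that add atoms: tert-butyl hydroperoxide, CC(C)(C)OO
Why: Sharpless asymmetric epoxidation with L-(+)-tartrate gives the (2S,3S)-epoxide, whose C3 becomes the chromene stereocentre; the isolated 6,7-alkene does not react.

**Step 2**
Reactants: 2
Product: 3 (2R,3S)-2-(chloromethyl)-3-methyl-3-(4-methylpent-3-en-1-yl)oxirane
Conditions: PPh3, CCl4, NaHCO3, reflux
Reagents that add atoms: carbon tetrachloride, ClC(Cl)(Cl)Cl
Why: Buffered Appel chlorination of the primary alcohol leaves the epoxide and both stereocentres untouched (the C2 descriptor changes only through CIP priority).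

**Step 3**
Reactants: 3
Product: 4 (3S)-3,7-dimethyloct-6-en-1-yn-3-ol
Conditions: n-BuLi (3.5 equiv), THF, −40 °C
Reagents that add atoms: none
Why: Base-induced double elimination of a 2,3-epoxy chloride (α-deprotonation and epoxide opening, then loss of HCl) gives the terminal propargylic alcohol; the C3–O bond is never broken, so (S) is retained.

**Step 4**
Reactants: 5 4-amino-3-methylphenol
Product: 6 2-methyl-4-(triisopropylsilyloxy)aniline
Conditions: TIPSCl, imidazole, DMF, rt
Reagents that add atoms: triisopropylsilyl chloride, CC(C)[Si](Cl)(C(C)C)C(C)C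
Why: Chemoselective O-silylation of the phenol over the aniline; the TIPS aryl ether tolerates the later bases and Pd steps.

**Step 5**
Reactants: 6
Product: 7 2-iodo-6-methyl-4-(triisopropylsilyloxy)aniline
Conditions: BnMe3N·ICl2, CaCO3, CH2Cl2/MeOH, rt
Reagents that add atoms: benzyltrimethylammonium dichloroiodate, C[N+](C)(C)Cc1ccccc1.Cl[I-]Cl
Why: Electrophilic aromatic iodination goes ortho to the strongly activating NH2, since the para position and the other ortho position are blocked.

**Step 6**
Reactants: 7
Product: 8 (4-bromo-3-iodo-5-methylphenoxy)triisopropylsilane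
Conditions: t-BuONO, CuBr2, MeCN, 0 °C → rt
Reagents that add atoms: copper(II) bromide, Br[Cu]Br
Why: Non-aqueous Sandmeyer bromination replaces NH2 by Br under near-neutral conditions that the silyl ether and aryl iodide tolerate.

**Step 7**
Reactants: 8 and 4
Product: 9 (3S)-1-[2-bromo-3-methyl-5-(triisopropylsilyloxy)phenyl]-3,7-dimethyloct-6-en-1-yn-3-ol
Conditions: PdCl2(PPh3)2 (3 mol%), CuI (5 mol%), Et3N, THF, rt
Reagents that add atoms: none
Why: Sonogashira coupling is selective for C–I over the adjacent C–Br at room temperature, and the tertiary carbinol is a spectator.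

**Step 8**
Reactants: 9
Product: 10 (1Z,3S)-1-[2-bromo-3-methyl-5-(triisopropylsilyloxy)phenyl]-3,7-dimethylocta-1,6-dien-3-ol
Conditions: H2 (1 atm), Lindlar catalyst, quinoline, EtOAc, rt
Reagents that add atoms: none (H2 only)
Why: Lindlar syn-semihydrogenation gives the Z-alkene needed for ring closure; the poisoned catalyst spares the aryl bromide and the trisubstituted alkene.

**Step 9**
Reactants: 10
Product: 11 (2S)-2,8-dimethyl-2-(4-methylpent-3-en-1-yl)-6-(triisopropylsilyloxy)-2H-chromene
Conditions: Pd(OAc)2 (5 mol%), 2-(di-tert-butylphosphino)-1,1′-binaphthyl (6 mol%), Cs2CO3, toluene, 70 °C, dark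
Reagents that add atoms: none
Why: Intramolecular Buchwald–Hartwig-type C–O coupling (tertiary alkoxide with no β-H, Z-alkene pre-organising a six-membered closure) forms the pyran ring through the aryl–O bond, so the C–O bond at the stereocentre is untouched and (S) is retained.

**Step 10**
Reactants: 11
Product: 12 (2E)-5-[(2S)-2,8-dimethyl-6-(triisopropylsilyloxy)-2H-chromen-2-yl]-2-methylpent-2-en-1-ol
Conditions: SeO2 (0.5 equiv), t-BuOOH, salicylic acid (cat.), CH2Cl2, 0 °C → rt; then NaBH4, MeOH, 0 °C
Reagents that add atoms: selenium dioxide, O=[Se]=O (reoxidised by t-BuOOH, CC(C)(C)OO)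
Why: Riley allylic oxidation (ene reaction then [2,3]-shift) is selective for the E-methyl of the terminal gem-dimethyl alkene; the chromene C3=C4 has no allylic hydrogen, and NaBH4 returns any over-oxidised enal to the alcohol.

**Step 11**
Reactants: 12
Product: 13 (2S)-2-[(3E)-5-bromo-4-methylpent-3-en-1-yl]-2,8-dimethyl-6-(triisopropylsilyloxy)-2H-chromene
Conditions: MsCl, Et3N, THF, −40 °C; then LiBr, −40 → 0 °C (used crude)
Reagents that add atoms: lithium bromide, [Li+].[Br-]
Why: Mesylation and SN2 displacement by bromide at the primary allylic carbon keep the E geometry.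

**Step 12**
Reactants: 14 3-bromodihydrofuran-2(3H)-one (racemic)
Product: 15 3-(phenylthio)dihydrofuran-2(3H)-one (racemic)
Conditions: PhSH, Et3N, CH2Cl2, 0 °C → rt
Reagents that add atoms: thiophenol, Sc1ccccc1
Why: SN2 displacement of the activated α-bromide by thiolate.

**Step 13**
Reactants: 15 and 16 5-bromo-2-methylpent-2-ene
Product: 17 3-(4-methylpent-3-en-1-yl)-3-(phenylthio)dihydrofuran-2(3H)-one (racemic)
Conditions: LDA, THF, −78 °C; then 16, HMPA, −78 °C → rt
Reagents that add atoms: none
Why: Alkylation of the sulfur-stabilised lactone enolate with a primary bromide; the racemic quaternary centre is destroyed in the next step.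

**Step 14**
Reactants: 17
Product: 18 3-(4-methylpent-3-en-1-yl)furan-2(5H)-one
Conditions: mCPBA (1.0 equiv), CH2Cl2, −78 °C; then toluene, CaCO3, 110 °C
Reagents that add atoms: none (the oxygen added leaves with PhSOH)
Why: Sulfide oxidation is much faster than epoxidation of the trisubstituted alkene at −78 °C, and thermal sulfoxide syn-elimination into the ring gives the endocyclic α-alkyl butenolide.

**Step 15**
Reactants: 18
Product: 19 triisopropyl{[3-(4-methylpent-3-en-1-yl)furan-2-yl]oxy}silane
Conditions: TIPSOTf, Et3N, CH2Cl2, 0 °C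
Reagents that add atoms: triisopropylsilyl triflate, CC(C)[Si](OS(=O)(=O)C(F)(F)F)(C(C)C)C(C)C
Why: Soft enolisation and O-silylation of the butenolide gives the aromatic 2-silyloxyfuran.

**Step 16**
Reactants: 19 and 13
Product: 20 triisopropyl{[5-[(2E)-5-[(2S)-2,8-dimethyl-6-(triisopropylsilyloxy)-2H-chromen-2-yl]-2-methylpent-2-en-1-yl]-3-(4-methylpent-3-en-1-yl)furan-2-yl]oxy}silane
Conditions: s-BuLi, TMEDA, THF, −78 °C; then 13, −78 → −20 °C (used directly)
Reagents that add atoms: none
Why: α-Lithiation of the furan at C5 (the only free α-position; C3 is blocked) and SN2 alkylation with the primary allylic bromide form the C5–CH2 bond regiospecifically with the E-alkene retained.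

**Step 17**
Reactants: 20
Product: 21 (5R)-5-[(2E)-5-[(2S)-2,8-dimethyl-6-(triisopropylsilyloxy)-2H-chromen-2-yl]-2-methylpent-2-en-1-yl]-3-(4-methylpent-3-en-1-yl)furan-2(5H)-one
Conditions: 3,3′-bis(2,4,6-triisopropylphenyl)-BINOL N-triflyl thiophosphoramide (5 mol%, antipode chosen for 5R), MeOH (1.5 equiv), toluene, −78 °C
Reagents that add atoms: none (MeOH supplies only H; the furan TIPS leaves as TIPSOMe)
Why: Proposed new method: catalytic enantioselective vinylogous (C5) protodesilylation of a 2-silyloxyfuran. The confined chiral acid protonates C5, the furan α-position where 2-silyloxyfurans accept cationic electrophiles, inside a chiral contact ion pair to give an O-silyl butenolidium ion; MeOH then removes silicon and returns the proton to the catalyst. The acidic, base-free medium cannot epimerise the new γ-centre, and the chromene centre is too remote to interfere, so the catalyst sets 5R. Any C3-protonated isomer can be re-silylated back to 20. The closest known reaction types are chiral Brønsted-acid-catalysed protonation of silyl enol ethers and silyl ketene acetals with an achiral stoichiometric proton source, and amine-catalysed γ-protonation in butenolide isomerisation.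

**Step 18**
Reactants: 21
Product: 22 tuberatolide B, (5R)-5-[(2E)-5-[(2S)-6-hydroxy-2,8-dimethyl-2H-chromen-2-yl]-2-methylpent-2-en-1-yl]-3-(4-methylpent-3-en-1-yl)furan-2(5H)-one
Conditions: TBAF/AcOH (1:1), THF, 0 °C
Reagents that add atoms: none
Why: Fluoride cleavage of the aryl silyl ether, buffered with AcOH so the epimerisable butenolide γ-H is not deprotonated.

## Compound list

1 | geraniol, (2E)-3,7-dimethylocta-2,6-dien-1-ol | CC(C)=CCC/C(C)=C/CO | starting material
2 | [(2S,3S)-3-methyl-3-(4-methylpent-3-en-1-yl)oxiran-2-yl]methanol | OC[C@@H]1O[C@@]1(C)CCC=C(C)C | intermediate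
3 | (2R,3S)-2-(chloromethyl)-3-methyl-3-(4-methylpent-3-en-1-yl)oxirane | ClC[C@@H]1O[C@@]1(C)CCC=C(C)C | intermediate
4 | (3S)-3,7-dimethyloct-6-en-1-yn-3-ol | CC(C)=CCC[C@](C)(O)C#C | intermediate
5 | 4-amino-3-methylphenol | Cc1cc(O)ccc1N | starting material
6 | 2-methyl-4-(triisopropylsilyloxy)aniline | Cc1cc(O[Si](C(C)C)(C(C)C)C(C)C)ccc1N | intermediate
7 | 2-iodo-6-methyl-4-(triisopropylsilyloxy)aniline | Cc1cc(O[Si](C(C)C)(C(C)C)C(C)C)cc(I)c1N | intermediate
8 | (4-bromo-3-iodo-5-methylphenoxy)triisopropylsilane | Cc1cc(O[Si](C(C)C)(C(C)C)C(C)C)cc(I)c1Br | intermediate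
9 | (3S)-1-[2-bromo-3-methyl-5-(triisopropylsilyloxy)phenyl]-3,7-dimethyloct-6-en-1-yn-3-ol | CC(C)=CCC[C@](C)(O)C#Cc1cc(O[Si](C(C)C)(C(C)C)C(C)C)cc(C)c1Br | intermediate
10 | (1Z,3S)-1-[2-bromo-3-methyl-5-(triisopropylsilyloxy)phenyl]-3,7-dimethylocta-1,6-dien-3-ol | CC(C)=CCC[C@](C)(O)/C=C\c1cc(O[Si](C(C)C)(C(C)C)C(C)C)cc(C)c1Br | intermediate
11 | (2S)-2,8-dimethyl-2-(4-methylpent-3-en-1-yl)-6-(triisopropylsilyloxy)-2H-chromene | CC(C)=CCC[C@@]1(C)C=Cc2cc(O[Si](C(C)C)(C(C)C)C(C)C)cc(C)c2O1 | intermediate
12 | (2E)-5-[(2S)-2,8-dimethyl-6-(triisopropylsilyloxy)-2H-chromen-2-yl]-2-methylpent-2-en-1-ol | OC/C(C)=C/CC[C@@]1(C)C=Cc2cc(O[Si](C(C)C)(C(C)C)C(C)C)cc(C)c2O1 | intermediate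
13 | (2S)-2-[(3E)-5-bromo-4-methylpent-3-en-1-yl]-2,8-dimethyl-6-(triisopropylsilyloxy)-2H-chromene | BrC/C(C)=C/CC[C@@]1(C)C=Cc2cc(O[Si](C(C)C)(C(C)C)C(C)C)cc(C)c2O1 | intermediate
14 | 3-bromodihydrofuran-2(3H)-one (α-bromo-γ-butyrolactone, racemic) | BrC1CCOC1=O | starting material
15 | 3-(phenylthio)dihydrofuran-2(3H)-one (racemic) | O=C1OCCC1Sc1ccccc1 | intermediate
16 | 5-bromo-2-methylpent-2-ene | CC(C)=CCCBr | starting material
17 | 3-(4-methylpent-3-en-1-yl)-3-(phenylthio)dihydrofuran-2(3H)-one (racemic) | CC(C)=CCCC1(Sc2ccccc2)CCOC1=O | intermediate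
18 | 3-(4-methylpent-3-en-1-yl)furan-2(5H)-one | CC(C)=CCCC1=CCOC1=O | intermediate
19 | triisopropyl{[3-(4-methylpent-3-en-1-yl)furan-2-yl]oxy}silane | CC(C)=CCCc1ccoc1O[Si](C(C)C)(C(C)C)C(C)C | intermediate
20 | triisopropyl{[5-[(2E)-5-[(2S)-2,8-dimethyl-6-(triisopropylsilyloxy)-2H-chromen-2-yl]-2-methylpent-2-en-1-yl]-3-(4-methylpent-3-en-1-yl)furan-2-yl]oxy}silane | CC(C)=CCCc1cc(C/C(C)=C/CC[C@@]2(C)C=Cc3cc(O[Si](C(C)C)(C(C)C)C(C)C)cc(C)c3O2)oc1O[Si](C(C)C)(C(C)C)C(C)C | intermediate
21 | (5R)-5-[(2E)-5-[(2S)-2,8-dimethyl-6-(triisopropylsilyloxy)-2H-chromen-2-yl]-2-methylpent-2-en-1-yl]-3-(4-methylpent-3-en-1-yl)furan-2(5H)-one | CC(C)=CCCC1=C[C@@H](C/C(C)=C/CC[C@@]2(C)C=Cc3cc(O[Si](C(C)C)(C(C)C)C(C)C)cc(C)c3O2)OC1=O | intermediate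
22 | tuberatolide B, (5R)-5-[(2E)-5-[(2S)-6-hydroxy-2,8-dimethyl-2H-chromen-2-yl]-2-methylpent-2-en-1-yl]-3-(4-methylpent-3-en-1-yl)furan-2(5H)-one | CC(C)=CCCC1=C[C@@H](C/C(C)=C/CC[C@@]2(C)C=Cc3cc(O)cc(C)c3O2)OC1=O | target

## Summary

**Total steps:** 18.

**Longest linear sequence:** 11 steps (1–3, 7–11, 16–18; the arene branch 4–6, 7–11, 16–18 is also 11).

**Three steps most likely to fail, with fallbacks:**

- **Step 17 (proposed new enantioselective C5-protonation).** The risks are low ee or competing C3-protonation. Fallback with known chemistry: set C5 with an auxiliary instead. Alkylate the sodium enolate of (S)-4-benzyl-3-[(4-methoxybenzyloxy)acetyl]oxazolidin-2-one with bromide 13 (Evans-type glycolate alkylation), reduce with LiBH4 and oxidise with Dess–Martin periodinane to the α-alkoxy aldehyde, run a Z-selective Still–Gennari/Ando olefination with the phosphonoacetate carrying the 4-methylpent-3-enyl group, then remove PMB so the hydroxy ester lactonises to 21.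
- **Step 16 (lithiated silyloxyfuran plus advanced allylic bromide).** The risks are incomplete lithiation, SN2′ attack and a labile product. Fallback: switch from the organolithium to electrophilic activation. Silver(I) trifluoroacetate-promoted C5-alkylation of silyloxyfuran 19 with 13 gives the butenolide as a C5-epimer mixture, which TIPSOTf/Et3N converts back to 20 for Step 17.
- **Step 10 (late-stage SeO2 oxidation on the chromene).** The risks are low conversion and over-oxidation. Fallback: move the oxidation to the start. Oxidise geranyl acetate with SeO2/t-BuOOH, protect the new C8–OH as a TBS ether, remove the acetate, and carry the oxygenated chain through Steps 1–3 and 7–9; PPTS/MeOH then unmasks the alcohol (the aryl OTIPS is stable) to give 12.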